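**Retrosynthetic overview**
- Glaucolide K ⇒ last-stage esters: methacrylate on the C8 alcohol, acetates on C1-OH and C13-OH (both carried as TBS ethers).
- Ten-membered carbocycle and butenolide ⇒ formed together in one new palladium-catalysed step from an open-chain 2,3-allenoic acid bearing the C8 aldehyde (C6–O and C7–C8 bonds).
- Allenoic acid ⇒ anti SN2' carbonylation of a propargylic mesylate (C11–C12), itself from anti-selective acetylide addition to an α,β-epoxy aldehyde (C6–C7).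
- Epoxide ⇒ Sharpless epoxidation of a geraniol-type allylic alcohol; C1/C10 ⇒ catalytic syn-crotylboration of an aldehyde cut from geranyl acetate; C8 aldehyde ⇒ hydroboration/oxidation of the crotyl vinyl group.
- Ring order: epoxide first (step 5), then butenolide and ten-membered ring simultaneously (step 12).

Assumption: geranyl acetate, (Z)-crotylboronic acid pinacol ester and tert-butyldimethyl(prop-2-yn-1-yloxy)silane are taken as commercial; Cn labels follow germacrane numbering (ring C1–C10, lactone carbons C11–C13, C14 on C10, C15 on C4); allene axes in SMILES are marked on the central carbon.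
Abbreviation: TBS = tert-butyldimethylsilyl.

**Route**

Step 1
Reactants: 1 geranyl acetate
Product: 3 (2E)-3-methyl-6-oxohex-2-en-1-yl acetate, via ozonide 2 (not isolated)
Conditions: O3 (1.0 equiv), CH2Cl2, −78 °C; then Me2S, −78 °C → rt
Reagents that add atoms: ozone, [O-][O+]=O
Why: Chemoselective ozonolysis, because the electron-rich 6,7-alkene reacts far faster than the 2,3-alkene deactivated by the allylic acetate, and reductive cleavage of the ozonide gives the C1 aldehyde with no stereocentre formed.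

Step 2
Reactants: 3 (2E)-3-methyl-6-oxohex-2-en-1-yl acetate; 4 (Z)-crotylboronic acid pinacol ester
Product: 6 (2E,6S,7S)-6-hydroxy-3,7-dimethylnona-2,8-dien-1-yl acetate, via pinacol borate ester 5 (not isolated)
Conditions: (R)-TRIP [(R)-3,3'-bis(2,4,6-triisopropylphenyl)-1,1'-binaphthyl-2,2'-diyl hydrogen phosphate] (5 mol%), 4 Å MS, toluene, −30 °C; aqueous work-up
Reagents that add atoms: none
Why: Chiral-phosphoric-acid-catalysed crotylboration through a closed chair transition state, in which the (Z)-crotyl geometry gives the syn product and the (R)-acid directs attack to the Re face of the aldehyde, setting C1 (S) and C10 (S).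

Step 3
Reactants: 6 (2E,6S,7S)-6-hydroxy-3,7-dimethylnona-2,8-dien-1-yl acetate
Product: 7 (2E,6S,7S)-6-[(TBS)oxy]-3,7-dimethylnona-2,8-dien-1-yl acetate
Conditions: TBSOTf, 2,6-lutidine, CH2Cl2, −78 °C
Reagents that add atoms: tert-butyldimethylsilyl triflate, CC(C)(C)[Si](C)(C)OS(=O)(=O)C(F)(F)F
Why: Silylation of the secondary alcohol under a hindered base, to which the acetate and both alkenes are inert.

Step 4
Reactants: 7 (2E,6S,7S)-6-[(TBS)oxy]-3,7-dimethylnona-2,8-dien-1-yl acetate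
Product: 8 (2E,6S,7S)-6-[(TBS)oxy]-3,7-dimethylnona-2,8-dien-1-ol
Conditions: K2CO3 (0.2 equiv), MeOH, 0 °C → rt
Reagents that add atoms: none
Why: Base-catalysed transesterification (methanolysis) frees the allylic alcohol while the TBS ether is stable.

Step 5
Reactants: 8 (2E,6S,7S)-6-[(TBS)oxy]-3,7-dimethylnona-2,8-dien-1-ol
Product: 9 {(2R,3R)-3-[(3S,4S)-3-[(TBS)oxy]-4-methylhex-5-en-1-yl]-3-methyloxiran-2-yl}methanol
Conditions: Ti(OiPr)4 (10 mol%), D-(−)-diethyl tartrate (12 mol%), t-BuOOH, 4 Å MS, CH2Cl2, −20 °C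
Reagents that add atoms: tert-butyl hydroperoxide, CC(C)(C)OO
Why: Sharpless asymmetric epoxidation under reagent control, where D-(−)-tartrate delivers oxygen to the face of the (E)-trisubstituted allylic alcohol that gives C4 (R) and C5 (R), and the isolated terminal alkene is untouched.

Step 6
Reactants: 9 {(2R,3R)-3-[(3S,4S)-3-[(TBS)oxy]-4-methylhex-5-en-1-yl]-3-methyloxiran-2-yl}methanol
Product: 10 (2S,3R)-3-[(3S,4S)-3-[(TBS)oxy]-4-methylhex-5-en-1-yl]-3-methyloxirane-2-carbaldehyde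
Conditions: TEMPO (10 mol%), PhI(OAc)2, CH2Cl2, 0 °C → rt; used crude
Reagents that add atoms: none
Why: Oxoammonium (TEMPO) oxidation of the primary alcohol stops at the aldehyde under near-neutral conditions that do not open the epoxide or epimerise C5.

Step 7
Reactants: 10 (2S,3R)-3-[(3S,4S)-3-[(TBS)oxy]-4-methylhex-5-en-1-yl]-3-methyloxirane-2-carbaldehyde; 11 tert-butyldimethyl(prop-2-yn-1-yloxy)silane
Product: 13 (1R)-4-[(TBS)oxy]-1-{(2R,3R)-3-[(3S,4S)-3-[(TBS)oxy]-4-methylhex-5-en-1-yl]-3-methyloxiran-2-yl}but-2-yn-1-ol, via lithium acetylide 12 (not isolated)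
Conditions: 11, n-BuLi, THF, −78 °C; then 10, −78 °C; AcOH quench
Reagents that add atoms: none
Why: 1,2-Addition of a lithium acetylide to the α,β-epoxy aldehyde under Felkin–Anh (Cornforth) control, with attack anti to the epoxide C–O bond, gives the anti (erythro) alcohol with C6 (R) (expected dr about 5:1, minor epimer removed by chromatography).

Step 8
Reactants: 13 (1R)-4-[(TBS)oxy]-1-{(2R,3R)-3-[(3S,4S)-3-[(TBS)oxy]-4-methylhex-5-en-1-yl]-3-methyloxiran-2-yl}but-2-yn-1-ol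
Product: 15 (1R)-4-[(TBS)oxy]-1-{(2R,3R)-3-[(3S,4S)-3-[(TBS)oxy]-6-hydroxy-4-methylhexyl]-3-methyloxiran-2-yl}but-2-yn-1-ol, via bis(9-BBN) adduct 14 (not isolated)
Conditions: 9-BBN (2.5 equiv), THF, 0 °C → rt; then 30% H2O2, aq. NaOAc, 0 °C → rt
Reagents that add atoms: hydrogen peroxide, OO
Why: Hydroboration–oxidation, in which 9-BBN adds anti-Markovnikov to the terminal alkene much faster than to the hindered internal alkyne (the free hydroxyl only forms a borinate cleaved on work-up) and buffered peroxide gives the C8 alcohol without Payne rearrangement.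

Step 9
Reactants: 15 (1R)-4-[(TBS)oxy]-1-{(2R,3R)-3-[(3S,4S)-3-[(TBS)oxy]-6-hydroxy-4-methylhexyl]-3-methyloxiran-2-yl}but-2-yn-1-ol
Product: 16 (3S,4S)-4-[(TBS)oxy]-6-{(2R,3R)-3-[(1R)-4-[(TBS)oxy]-1-hydroxybut-2-yn-1-yl]-2-methyloxiran-2-yl}-3-methylhexanal
Conditions: TEMPO (10 mol%), PhI(OAc)2 (1.1 equiv), CH2Cl2, 0 °C → rt
Reagents that add atoms: none
Why: TEMPO/PhI(OAc)2 oxidation is selective for the unhindered primary alcohol over the hindered secondary propargylic alcohol and gives the C8 aldehyde.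

Step 10
Reactants: 16 (3S,4S)-4-[(TBS)oxy]-6-{(2R,3R)-3-[(1R)-4-[(TBS)oxy]-1-hydroxybut-2-yn-1-yl]-2-methyloxiran-2-yl}-3-methylhexanal
Product: 17 (1R)-4-[(TBS)oxy]-1-{(2R,3R)-3-[(3S,4S)-3-[(TBS)oxy]-4-methyl-6-oxohexyl]-3-methyloxiran-2-yl}but-2-yn-1-yl methanesulfonate
Conditions: MsCl, Et3N, CH2Cl2, −40 °C; used directly
Reagents that add atoms: methanesulfonyl chloride, CS(=O)(=O)Cl
Why: Sulfonylation (mesylation) of the propargylic alcohol proceeds with retention at C6 and leaves the aldehyde and epoxide untouched at low temperature.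

Step 11
Reactants: 17 (1R)-4-[(TBS)oxy]-1-{(2R,3R)-3-[(3S,4S)-3-[(TBS)oxy]-4-methyl-6-oxohexyl]-3-methyloxiran-2-yl}but-2-yn-1-yl methanesulfonate
Product: 18 (aR)-2-{[(TBS)oxy]methyl}-4-{(2R,3R)-3-[(3S,4S)-3-[(TBS)oxy]-4-methyl-6-oxohexyl]-3-methyloxiran-2-yl}buta-2,3-dienoic acid
Conditions: Pd(PPh3)4 (5 mol%), CO (1 atm), 2,6-lutidine, THF/H2O (10:1), 0 °C → rt
Reagents that add atoms: carbon monoxide, [C-]#[O+]; water, O
Why: Palladium-catalysed carbonylation of a propargylic mesylate, in which anti SN2' oxidative addition of zerovalent palladium, CO insertion and hydrolysis give the 2,3-allenoic acid and convert the C6 (R) centre into the (aR) allene axis.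

Step 12
Reactants: 18 (aR)-2-{[(TBS)oxy]methyl}-4-{(2R,3R)-3-[(3S,4S)-3-[(TBS)oxy]-4-methyl-6-oxohexyl]-3-methyloxiran-2-yl}buta-2,3-dienoic acid
Product: 19 (1S,4R,5R,6S,8S,10S)-1,13-bis[(TBS)oxy]-4,5-epoxy-8-hydroxygermacr-7(11)-en-12,6-olide
Conditions: Pd(OAc)2 (10 mol%), 4-tert-butyl-2-(pyridin-2-yl)-4,5-dihydrooxazole (12 mol%, antipode that gives the drawn C8 configuration), 4 Å MS, 1,4-dioxane, 50 °C, syringe-pump addition of 18 over 12 h (final 2 mM)
Reagents that add atoms: none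
Why: Proposed new method: divalent palladium activates the C6=C7 bond of the allene for anti attack by the carboxylate (lactonising oxypalladation, relaying the (aR) axis to C6 (S)) to give a butenolid-4-yl–palladium species that, instead of being protonated, adds across the tethered C8 aldehyde (1,2-insertion) to close the ten-membered ring, the palladium alkoxide then being protonated by incoming acid so that no redox change is needed and slow addition keeps free acid too low for protodepalladation, while the chiral pyridine–oxazoline ligand is proposed to select the aldehyde face that gives C8 (S); the closest known reactions are the divalent-palladium-catalysed coupling-cyclisations of 2,3-allenoic acids to 4-substituted butenolides and the Pd(OAc)2/bipyridine-catalysed oxypalladation–carbonyl-addition cyclisations of alkynes carrying an aldehyde, which so far form only five- and six-membered rings.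

Step 13
Reactants: 19 (1S,4R,5R,6S,8S,10S)-1,13-bis[(TBS)oxy]-4,5-epoxy-8-hydroxygermacr-7(11)-en-12,6-olide
Product: 20 (1S,4R,5R,6S,8S,10S)-1,13-bis[(TBS)oxy]-4,5-epoxy-8-(methacryloyloxy)germacr-7(11)-en-12,6-olide
Conditions: methacrylic anhydride, Et3N, DMAP (10 mol%), CH2Cl2, 0 °C → rt
Reagents that add atoms: methacrylic anhydride, C=C(C)C(=O)OC(=O)C(C)=C
Why: DMAP-catalysed acylation (esterification) of the only free hydroxyl, the allylic C8 alcohol, with retention of configuration.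

Step 14
Reactants: 20 (1S,4R,5R,6S,8S,10S)-1,13-bis[(TBS)oxy]-4,5-epoxy-8-(methacryloyloxy)germacr-7(11)-en-12,6-olide
Product: 21 (1S,4R,5R,6S,8S,10S)-4,5-epoxy-1,13-dihydroxy-8-(methacryloyloxy)germacr-7(11)-en-12,6-olide
Conditions: HF·pyridine, pyridine, THF, 0 °C → rt
Reagents that add atoms: none
Why: Fluoride-mediated desilylation with pyridine-buffered HF removes both TBS ethers while the buffered medium spares the epoxide, the butenolide and the methacrylate.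

Step 15
Reactants: 21 (1S,4R,5R,6S,8S,10S)-4,5-epoxy-1,13-dihydroxy-8-(methacryloyloxy)germacr-7(11)-en-12,6-olide
Product: 22 glaucolide K
Conditions: Ac2O, pyridine, DMAP (5 mol%), CH2Cl2, 0 °C → rt
Reagents that add atoms: acetic anhydride, CC(=O)OC(C)=O
Why: DMAP-catalysed acetylation of the primary C13 and secondary C1 hydroxyls completes the target without touching any stereocentre.

**Compound list**

1 | geranyl acetate, (2E)-3,7-dimethylocta-2,6-dien-1-yl acetate | CC(C)=CCC/C(C)=C/COC(C)=O | starting material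
2 | 5-[(3E)-5-acetoxy-3-methylpent-3-en-1-yl]-3,3-dimethyl-1,2,4-trioxolane (ozonide, ring carbon unspecified) | CC1(C)OOC(CC/C(C)=C/COC(C)=O)O1 | intermediate
3 | (2E)-3-methyl-6-oxohex-2-en-1-yl acetate | O=CCC/C(C)=C/COC(C)=O | intermediate
4 | (Z)-crotylboronic acid pinacol ester, 2-[(2Z)-but-2-en-1-yl]-4,4,5,5-tetramethyl-1,3,2-dioxaborolane | C/C=C\CB1OC(C)(C)C(C)(C)O1 | starting material
5 | (2E,6S,7S)-3,7-dimethyl-6-[(4,4,5,5-tetramethyl-1,3,2-dioxaborolan-2-yl)oxy]nona-2,8-dien-1-yl acetate | C=C[C@H](C)[C@@H](OB1OC(C)(C)C(C)(C)O1)CC/C(C)=C/COC(C)=O | intermediate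
6 | (2E,6S,7S)-6-hydroxy-3,7-dimethylnona-2,8-dien-1-yl acetate | C=C[C@H](C)[C@@H](O)CC/C(C)=C/COC(C)=O | intermediate
7 | (2E,6S,7S)-6-[(TBS)oxy]-3,7-dimethylnona-2,8-dien-1-yl acetate | C=C[C@H](C)[C@@H](O[Si](C)(C)C(C)(C)C)CC/C(C)=C/COC(C)=O | intermediate
8 | (2E,6S,7S)-6-[(TBS)oxy]-3,7-dimethylnona-2,8-dien-1-ol | C=C[C@H](C)[C@@H](O[Si](C)(C)C(C)(C)C)CC/C(C)=C/CO | intermediate
9 | {(2R,3R)-3-[(3S,4S)-3-[(TBS)oxy]-4-methylhex-5-en-1-yl]-3-methyloxiran-2-yl}methanol | C=C[C@H](C)[C@@H](O[Si](C)(C)C(C)(C)C)CC[C@@]1(C)O[C@@H]1CO | intermediate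
10 | (2S,3R)-3-[(3S,4S)-3-[(TBS)oxy]-4-methylhex-5-en-1-yl]-3-methyloxirane-2-carbaldehyde | C=C[C@H](C)[C@@H](O[Si](C)(C)C(C)(C)C)CC[C@@]1(C)O[C@@H]1C=O | intermediate
11 | tert-butyldimethyl(prop-2-yn-1-yloxy)silane | C#CCO[Si](C)(C)C(C)(C)C | starting material
12 | {3-[(TBS)oxy]prop-1-yn-1-yl}lithium | [Li]C#CCO[Si](C)(C)C(C)(C)C | intermediate
13 | (1R)-4-[(TBS)oxy]-1-{(2R,3R)-3-[(3S,4S)-3-[(TBS)oxy]-4-methylhex-5-en-1-yl]-3-methyloxiran-2-yl}but-2-yn-1-ol | C=C[C@H](C)[C@@H](O[Si](C)(C)C(C)(C)C)CC[C@@]1(C)O[C@@H]1[C@H](O)C#CCO[Si](C)(C)C(C)(C)C | intermediate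
14 | bis(9-borabicyclo[3.3.1]nonan-9-yl) adduct of 13 (one boron on C8, one on the propargylic oxygen) | C(B1C2CCCC1CCC2)C[C@H](C)[C@@H](O[Si](C)(C)C(C)(C)C)CC[C@@]3(C)O[C@@H]3[C@H](OB4C5CCCC4CCC5)C#CCO[Si](C)(C)C(C)(C)C | intermediate
15 | (1R)-4-[(TBS)oxy]-1-{(2R,3R)-3-[(3S,4S)-3-[(TBS)oxy]-6-hydroxy-4-methylhexyl]-3-methyloxiran-2-yl}but-2-yn-1-ol | OCC[C@H](C)[C@@H](O[Si](C)(C)C(C)(C)C)CC[C@@]1(C)O[C@@H]1[C@H](O)C#CCO[Si](C)(C)C(C)(C)C | intermediate
16 | (3S,4S)-4-[(TBS)oxy]-6-{(2R,3R)-3-[(1R)-4-[(TBS)oxy]-1-hydroxybut-2-yn-1-yl]-2-methyloxiran-2-yl}-3-methylhexanal | O=CC[C@H](C)[C@@H](O[Si](C)(C)C(C)(C)C)CC[C@@]1(C)O[C@@H]1[C@H](O)C#CCO[Si](C)(C)C(C)(C)C | intermediate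
17 | (1R)-4-[(TBS)oxy]-1-{(2R,3R)-3-[(3S,4S)-3-[(TBS)oxy]-4-methyl-6-oxohexyl]-3-methyloxiran-2-yl}but-2-yn-1-yl methanesulfonate | O=CC[C@H](C)[C@@H](O[Si](C)(C)C(C)(C)C)CC[C@@]1(C)O[C@@H]1[C@H](OS(C)(=O)=O)C#CCO[Si](C)(C)C(C)(C)C | intermediate
18 | (aR)-2-{[(TBS)oxy]methyl}-4-{(2R,3R)-3-[(3S,4S)-3-[(TBS)oxy]-4-methyl-6-oxohexyl]-3-methyloxiran-2-yl}buta-2,3-dienoic acid | O=CC[C@H](C)[C@@H](O[Si](C)(C)C(C)(C)C)CC[C@@]1(C)O[C@@H]1C([H])=[C@]=C(CO[Si](C)(C)C(C)(C)C)C(=O)O | intermediate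
19 | (1S,4R,5R,6S,8S,10S)-1,13-bis[(TBS)oxy]-4,5-epoxy-8-hydroxygermacr-7(11)-en-12,6-olide | O[C@H]1C[C@H](C)[C@@H](O[Si](C)(C)C(C)(C)C)CC[C@@]2(C)O[C@@H]2[C@H]2OC(=O)C(CO[Si](C)(C)C(C)(C)C)=C12 | intermediate
20 | (1S,4R,5R,6S,8S,10S)-1,13-bis[(TBS)oxy]-4,5-epoxy-8-(methacryloyloxy)germacr-7(11)-en-12,6-olide | C=C(C)C(=O)O[C@H]1C[C@H](C)[C@@H](O[Si](C)(C)C(C)(C)C)CC[C@@]2(C)O[C@@H]2[C@H]2OC(=O)C(CO[Si](C)(C)C(C)(C)C)=C12 | intermediate
21 | (1S,4R,5R,6S,8S,10S)-4,5-epoxy-1,13-dihydroxy-8-(methacryloyloxy)germacr-7(11)-en-12,6-olide | C=C(C)C(=O)O[C@H]1C[C@H](C)[C@@H](O)CC[C@@]2(C)O[C@@H]2[C@H]2OC(=O)C(CO)=C12 | intermediate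
22 | glaucolide K, (1S,4R,5R,6S,8S,10S)-1,13-diacetoxy-4,5-epoxy-8-(methacryloyloxy)germacr-7(11)-en-12,6-olide | C=C(C)C(=O)O[C@H]1C[C@H](C)[C@@H](OC(C)=O)CC[C@@]2(C)O[C@@H]2[C@H]2OC(=O)C(COC(C)=O)=C12 | target

**Step count and risks**

Total step count: 15. Longest linear sequence: 15 steps (1 → 22).

Three steps most likely to fail:

Step 12 (the proposed new step). Insertion of a remote aldehyde into the alkenyl–palladium bond through a ten-membered transition state may lose to protodepalladation (giving the simple 4-H butenolide), and the C8 face selectivity is unproven. The fallback uses known chemistry, sets out from 18 and returns at 19. Iodolactonisation of 18 (I2, NaHCO3, MeCN, 0 °C; anti addition with the same axis-to-centre transfer) gives (3S,4S)-4-[(TBS)oxy]-6-{(2R,3R)-3-[(2R)-3-iodo-4-{[(TBS)oxy]methyl}-5-oxo-2,5-dihydrofuran-2-yl]-2-methyloxiran-2-yl}-3-methylhexanal F1. A Nozaki–Hiyama–Kishi macrocyclisation (CrCl2, NiCl2 1 mol%, DMSO/THF, 2 mM, rt) then forms the C7–C8 bond and gives 19 together with its C8 epimer, (1S,4R,5R,6S,8R,10S)-1,13-bis[(TBS)oxy]-4,5-epoxy-8-hydroxygermacr-7(11)-en-12,6-olide F2. If the ratio is poor the mixture is oxidised (Dess–Martin periodinane, NaHCO3, CH2Cl2) to the ketone (1S,4R,5R,6S,10S)-1,13-bis[(TBS)oxy]-4,5-epoxy-8-oxogermacr-7(11)-en-12,6-olide F3. Reduction with (R)-2-methyl-CBS-oxazaborolidine and catecholborane (toluene, −78 °C; the alkenyl group acts as the large substituent) then returns to 19.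

Step 11. The labile mesylate may ionise or hydrolyse, the methanesulfonic acid formed may open the epoxide, and zerovalent palladium may attack the epoxide next to the new allene. The fallback sets out from 16 and returns at 19. Methyl chloroformate and pyridine (CH2Cl2, 0 °C) give the stable carbonate (1R)-4-[(TBS)oxy]-1-{(2R,3R)-3-[(3S,4S)-3-[(TBS)oxy]-4-methyl-6-oxohexyl]-3-methyloxiran-2-yl}but-2-yn-1-yl methyl carbonate F4. Neutral decarboxylative methoxycarbonylation (Pd2(dba)3 2.5 mol%, PPh3, CO 1 atm, MeOH, 40 °C; anti SN2') gives methyl (aR)-2-{[(TBS)oxy]methyl}-4-{(2R,3R)-3-[(3S,4S)-3-[(TBS)oxy]-4-methyl-6-oxohexyl]-3-methyloxiran-2-yl}buta-2,3-dienoate F5. Iodolactonisation of this ester (I2, MeCN/H2O, rt) gives the iodobutenolide aldehyde F1, which is carried on as in the fallback for step 12 through the alcohol epimer F2 and the ketone F3 to 19. This removes the strong acid and the free allenoic acid, but the palladium/epoxide risk remains.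

Step 7. Felkin–Anh control in acetylide additions to α,β-epoxy aldehydes can be modest. The fallback sets out from 10 and returns at 13. The addition is run without regard to selectivity and gives 13 with its epimer, (1S)-4-[(TBS)oxy]-1-{(2R,3R)-3-[(3S,4S)-3-[(TBS)oxy]-4-methylhex-5-en-1-yl]-3-methyloxiran-2-yl}but-2-yn-1-ol F6. The mixture is oxidised (Dess–Martin periodinane, NaHCO3, CH2Cl2) to 4-[(TBS)oxy]-1-{(2S,3R)-3-[(3S,4S)-3-[(TBS)oxy]-4-methylhex-5-en-1-yl]-3-methyloxiran-2-yl}but-2-yn-1-one F7. Reduction with Zn(BH4)2 (Et2O, −30 °C), through a zinc chelate of the carbonyl and epoxide oxygens, gives the erythro alcohol and returns to 13.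

Further compounds
F1 | step 12 | (3S,4S)-4-[(TBS)oxy]-6-{(2R,3R)-3-[(2R)-3-iodo-4-{[(TBS)oxy]methyl}-5-oxo-2,5-dihydrofuran-2-yl]-2-methyloxiran-2-yl}-3-methylhexanal | O=CC[C@H](C)[C@@H](O[Si](C)(C)C(C)(C)C)CC[C@@]1(C)O[C@@H]1[C@H]1OC(=O)C(CO[Si](C)(C)C(C)(C)C)=C1I
F2 | step 12 | (1S,4R,5R,6S,8R,10S)-1,13-bis[(TBS)oxy]-4,5-epoxy-8-hydroxygermacr-7(11)-en-12,6-olide | O[C@@H]1C[C@H](C)[C@@H](O[Si](C)(C)C(C)(C)C)CC[C@@]2(C)O[C@@H]2[C@H]2OC(=O)C(CO[Si](C)(C)C(C)(C)C)=C12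
F3 | step 12 | (1S,4R,5R,6S,10S)-1,13-bis[(TBS)oxy]-4,5-epoxy-8-oxogermacr-7(11)-en-12,6-olide | O=C1C[C@H](C)[C@@H](O[Si](C)(C)C(C)(C)C)CC[C@@]2(C)O[C@@H]2[C@H]2OC(=O)C(CO[Si](C)(C)C(C)(C)C)=C12
F4 | step 11 | (1R)-4-[(TBS)oxy]-1-{(2R,3R)-3-[(3S,4S)-3-[(TBS)oxy]-4-methyl-6-oxohexyl]-3-methyloxiran-2-yl}but-2-yn-1-yl methyl carbonate | O=CC[C@H](C)[C@@H](O[Si](C)(C)C(C)(C)C)CC[C@@]1(C)O[C@@H]1[C@H](OC(=O)OC)C#CCO[Si](C)(C)C(C)(C)C
F5 | step 11 | methyl (aR)-2-{[(TBS)oxy]methyl}-4-{(2R,3R)-3-[(3S,4S)-3-[(TBS)oxy]-4-methyl-6-oxohexyl]-3-methyloxiran-2-yl}buta-2,3-dienoate | O=CC[C@H](C)[C@@H](O[Si](C)(C)C(C)(C)C)CC[C@@]1(C)O[C@@H]1C([H])=[C@]=C(CO[Si](C)(C)C(C)(C)C)C(=O)OC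
F6 | step 7 | (1S)-4-[(TBS)oxy]-1-{(2R,3R)-3-[(3S,4S)-3-[(TBS)oxy]-4-methylhex-5-en-1-yl]-3-methyloxiran-2-yl}but-2-yn-1-ol | C=C[C@H](C)[C@@H](O[Si](C)(C)C(C)(C)C)CC[C@@]1(C)O[C@@H]1[C@@H](O)C#CCO[Si](C)(C)C(C)(C)C
F7 | step 7 | 4-[(TBS)oxy]-1-{(2S,3R)-3-[(3S,4S)-3-[(TBS)oxy]-4-methylhex-5-en-1-yl]-3-methyloxiran-2-yl}but-2-yn-1-one | C=C[C@H](C)[C@@H](O[Si](C)(C)C(C)(C)C)CC[C@@]1(C)O[C@@H]1C(=O)C#CCO[Si](C)(C)C(C)(C)C
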